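**Plan**

- Cuts, in order: C2–C3 (ring A, pinacol retron of the cis-2,3-diol); then C5–C6 and C9–C10 together (ring B); then a helper link O19–SiMe2–C7. The pieces are a C11 enyne from (R)-citronellic acid and a C8 enal built around C4 of a tris(hydroxymethyl)ethane derivative. C2 is added as a one-carbon ylide.
- Enabling feature: ring B is a cyclohexene whose C7=C8 bond lies opposite the C5–C10 bond, which is a Diels–Alder retron (diene C6=C7–C8=C9, dienophile C5=C10). O19 sits on C4, next to C5, and can be tied to C7 by one SiMe2 unit. C1 on C10 serves as the activating formyl group.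
- Forward order: the fragments are joined by alkyne hydrosilylation. Ring B closes in the tethered cycloaddition, together with a temporary seven-membered oxasila ring. C2 is then added at C1, silicon is excised, O19 is acetylated, and ring A closes last.
- Stereochemistry: C13 is bought and C4 comes from a catalytic desymmetrisation. C5, C9 and C10 arise in one event: the E-enal gives the trans fusion, the endo-locked tether plus the E-diene gives C9, and C4 chooses the face. C2 and C3 arise in the Sm(III)-chelated pinacol closure under control of the axial C19 and C20 groups.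

Key step: step 11

Remark: atoms carry labdane numbers throughout (C19 = acetoxymethyl carbon, C20 = angular methyl, C15 = acid carbon). The sense of induction in step 6 is set by the choice of ligand antipode.

**Step 1**
Reactants: 1 (R)-citronellic acid
Product: 2 tert-butyl (3R)-3,7-dimethyloct-6-enoate
Conditions: Boc2O, DMAP (cat.), t-BuOH, 35 °C
Reagents that add atoms: di-tert-butyl dicarbonate CC(C)(C)OC(=O)OC(=O)OC(C)(C)C
Why: DMAP-catalysed tert-butyl esterification through the mixed carbonic anhydride masks the acid in a form that resists ylides, fluoride and SmI2, and C13 is not touched.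

**Step 2**
Reactants: 2 tert-butyl (3R)-3,7-dimethyloct-6-enoate
Product: 3 tert-butyl (3R,6E)-3,7-dimethyl-8-oxooct-6-enoate
Conditions: SeO2 (1.2 equiv), 1,4-dioxane, 80 °C
Reagents that add atoms: selenium dioxide O=[Se]=O
Why: Riley allylic oxidation (ene reaction, then [2,3]-sigmatropic shift) attacks the methyl group trans to the chain of a gem-dimethyl alkene and so should give the E-enal.

**Step 3**
Reactants: 3 tert-butyl (3R,6E)-3,7-dimethyl-8-oxooct-6-enoate
Product: 4 tert-butyl (3R,6E)-3,7-dimethylnon-6-en-8-ynoate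
Conditions: TMSCHN2, LDA, THF, −78 °C to rt
Reagents that add atoms: (trimethylsilyl)diazomethane C[Si](C)(C)C=[N+]=[N-]
Why: Colvin homologation (1,2-addition, loss of silanolate and N2, 1,2-hydrogen shift of the alkylidene carbene) turns the non-enolisable enal into the terminal enyne and leaves the E double bond and the hindered ester alone.

**Step 4**
Reactants: 5 (2,2,5-trimethyl-1,3-dioxan-5-yl)methanol
Product: 6 2,2,5-trimethyl-1,3-dioxane-5-carbaldehyde
Conditions: TEMPO (cat.), PhI(OAc)2, CH2Cl2, rt
Reagents that add atoms: none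
Why: Oxoammonium (TEMPO) oxidation of a primary neopentyl alcohol stops at the aldehyde, which has no α-hydrogen.

**Step 5**
Reactants: 6 2,2,5-trimethyl-1,3-dioxane-5-carbaldehyde
Product: 7 2-(dimethoxymethyl)-2-methylpropane-1,3-diol
Conditions: HC(OMe)3 (1.2 equiv), TsOH·H2O (cat.), MeOH, rt
Reagents that add atoms: trimethyl orthoformate COC(OC)OC
Why: Acid-catalysed acetalisation of the aldehyde and transacetalisation of the acetonide in methanol run in the same flask, and an internal acetal is excluded because it would be a four-membered ring.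

**Step 6**
Reactants: 7 2-(dimethoxymethyl)-2-methylpropane-1,3-diol
Product: 8 (2R)-2-(dimethoxymethyl)-3-hydroxy-2-methylpropyl benzoate
Conditions: BzCl, Et3N, CuCl2/chiral bis(oxazoline) ligand (10 mol %), THF, 0 °C
Reagents that add atoms: benzoyl chloride O=C(Cl)c1ccccc1
Why: Catalytic enantioselective desymmetrisation of a 2,2-disubstituted propane-1,3-diol by Cu(II)-mediated monobenzoylation acylates one enantiotopic CH2OH of the chelated diol and thereby sets C4 (the benzoylated arm is C19, the free arm is C5).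

**Step 7**
Reactants: 8 (2R)-2-(dimethoxymethyl)-3-hydroxy-2-methylpropyl benzoate
Product: 9 (2S)-2-(dimethoxymethyl)-2-methyl-3-oxopropyl benzoate
Conditions: TEMPO (cat.), PhI(OAc)2, CH2Cl2, rt
Reagents that add atoms: none
Why: TEMPO oxidation gives an aldehyde on a quaternary carbon, so neither epimerisation nor β-elimination of benzoate is possible (the descriptor changes by priority only).

**Step 8**
Reactants: 9 (2S)-2-(dimethoxymethyl)-2-methyl-3-oxopropyl benzoate
Product: 10 (2R,3E)-2-(dimethoxymethyl)-2,4-dimethyl-5-oxopent-3-en-1-yl benzoate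
Conditions: Ph3P=C(Me)CHO, PhMe, 100 °C
Reagents that add atoms: 2-(triphenylphosphoranylidene)propanal CC(C=O)=P(c1ccccc1)(c1ccccc1)c1ccccc1
Why: Wittig reaction of a stabilised ylide is E-selective under thermodynamic control and places C4 trans to the formyl group C1, the geometry that later becomes the trans ring fusion.

**Step 9**
Reactants: 10 (2R,3E)-2-(dimethoxymethyl)-2,4-dimethyl-5-oxopent-3-en-1-yl benzoate
Product: 11 (2E,4R)-4-(dimethoxymethyl)-5-hydroxy-2,4-dimethylpent-2-enal
Conditions: K2CO3 (cat.), MeOH, 0 °C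
Reagents that add atoms: none
Why: Base-catalysed transesterification frees O19, and the E geometry keeps the hydroxyl group away from the formyl group so that no lactol can form.

**Step 10**
Reactants: 11 (2E,4R)-4-(dimethoxymethyl)-5-hydroxy-2,4-dimethylpent-2-enal; 4 tert-butyl (3R,6E)-3,7-dimethylnon-6-en-8-ynoate
Product: 13 silicon-tethered triene (O19–SiMe2–C7 link; E-diene; E-enal), via dimethylsilyl ether 12 (not isolated)
Conditions: (HMe2Si)2NH, neat, 40 °C, then evaporate; 4, [Cp*Ru(MeCN)3]PF6 (5 mol %), CH2Cl2, 0 °C to rt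
Reagents that add atoms: 1,1,3,3-tetramethyldisilazane C[SiH](C)N[SiH](C)C
Why: O-silylation followed by cationic-ruthenium Markovnikov hydrosilylation of the terminal alkyne puts silicon on the internal carbon C7 and hydrogen on C6, giving the 2-silyl-1,3-diene and joining the fragments in one flask.

**Step 11**
Reactants: 13 silicon-tethered triene
Product: 14 bridged cycloadduct (ring B closed; SiMe2–O–C19–C4 bridge from C7 to C5; formyl C1 and methyl C20 on C10)
Conditions: PhMe (0.01 M), BHT (cat.), 160 °C, sealed tube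
Reagents that add atoms: none
Why: Concerted, asynchronous [π4s+π2s] cycloaddition of the 2-silyl diene C6=C7–C8=C9 to the enal bond C5=C10, whose closest known reaction type is the type 2 intramolecular Diels–Alder reaction of 2-silyl dienes joined to the dienophile through a cleavable Si–O link. Ring B closes in the suprafacial [4+2] mode, and the seven-membered oxasila ring (C5–C4–C19–O–Si–C7–C6) closes with it in the 1,3-bridged mode, giving a bicyclo[4.3.1]decene whose bridgehead C7=C8 bond is relaxed by the long Si–C and Si–O bonds. C5 and C10 are set because the E-enal geometry is carried over suprafacially, so C4 and C1 end up trans on ring B (H5 anti to C20), which is the future trans-decalin fusion. C9 is set because the four-atom tether can span C7 and C5 only if C4, and with it the cis methyl C20, lies endo under the diene, so the outside C11 chain of the E-diene ends cis to C4 and C20 and the formyl group exo, whereas the untethered reaction would place the bulky C4 exo and give the C9 epimer. The face is chosen by C4: with the C19 arm held inside, the branched dimethoxymethyl group should stand anti to the forming C5–C6 bond and the methyl group in the crowded outside position, which leads to the 4R,5S relation. The required regioselectivity (C6 to C5, C9 to C10) is secured both by the tether length and by the match of the enal β-carbon C5 with the unsubstituted diene terminus C6, and the ester, acetal and silyl ether are inert at this temperature.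

**Step 12**
Reactants: 14 bridged cycloadduct
Product: 15 bridged methyl enol ether (C1=C2–OMe, E/Z mixture)
Conditions: MeOCH2PPh3Cl, KOt-Bu, THF, 0 °C to rt
Reagents that add atoms: (methoxymethyl)triphenylphosphonium chloride COC[P+](c1ccccc1)(c1ccccc1)c1ccccc1.[Cl-]
Why: Wittig methoxymethylenation adds C2 to the non-enolisable neopentyl aldehyde while O19 is still tied up, so no C1/O19 lactol can interfere.

**Step 13**
Reactants: 15 bridged methyl enol ether
Product: 16 tert-butyl (4R,5S,9R,10S,13R)-19-hydroxy-2,3,3-trimethoxy-2,3-secolabda-1,7-dien-15-oate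
Conditions: TBAF (4 equiv), THF–DMF, 60 °C
Reagents that add atoms: none
Why: Fluoride opens the siloxane and protodesilylates the vinylsilane at the ipso carbon, helped by release of bridgehead strain, so C7 gains hydrogen, the double bond stays at C7=C8 and O19 is set free.

**Step 14**
Reactants: 16 tert-butyl 19-hydroxy-2,3,3-trimethoxy-2,3-secolabda-1,7-dien-15-oate
Product: 17 tert-butyl (4R,5S,9R,10S,13R)-19-acetoxy-2,3,3-trimethoxy-2,3-secolabda-1,7-dien-15-oate
Conditions: Ac2O, pyridine, DMAP (cat.), CH2Cl2, rt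
Reagents that add atoms: acetic anhydride CC(=O)OC(C)=O
Why: DMAP-catalysed acetylation meets only one hydroxyl group, so the acetate of the target is placed without any selectivity problem.

**Step 15**
Reactants: 17 tert-butyl 19-acetoxy-2,3,3-trimethoxy-2,3-secolabda-1,7-dien-15-oate
Product: 18 tert-butyl (4R,5S,9R,10S,13R)-19-acetoxy-2,3-dioxo-2,3-secolabd-7-en-15-oate
Conditions: TsOH·H2O (cat.), acetone–H2O, rt; used at once
Reagents that add atoms: water O
Why: Mild acid hydrolysis unmasks the enol ether (C2) and the dimethyl acetal (C3) together, and the acetoxy aldehyde cannot eliminate because C4 carries no hydrogen.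

**Step 16**
Reactants: 18 tert-butyl 19-acetoxy-2,3-dioxo-2,3-secolabd-7-en-15-oate
Product: 19 tert-butyl (2S,3R,4R,5S,9R,10S,13R)-19-acetoxy-2,3-dihydroxylabd-7-en-15-oate
Conditions: SmI2 (3 equiv), t-BuOH (2 equiv), THF, −78 °C to rt
Reagents that add atoms: none
Why: SmI2 pinacol cyclisation of a 1,6-dialdehyde holds both ketyl oxygens cis on one Sm(III) centre and, in the chair-like closure of ring A, on the face opposite to the axial C19 and C20 groups, so O2 should become equatorial and O3 axial, whereas the other cis pair would force O2 into a double 1,3-diaxial contact.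

**Step 17**
Reactants: 19 tert-butyl 19-acetoxy-2,3-dihydroxylabd-7-en-15-oate
Product: 20 target acid
Conditions: TFA–CH2Cl2 (1:5), 0 °C
Reagents that add atoms: none
Why: Acidolysis of the tert-butyl ester (loss of isobutene) spares the primary acetate, and acyl migration to O3 is geometrically excluded because C19 and O3 are trans-diaxial.

**Compound list**

1 | (R)-citronellic acid, (3R)-3,7-dimethyloct-6-enoic acid | CC(C)=CCC[C@@H](C)CC(=O)O | starting material
2 | tert-butyl (3R)-3,7-dimethyloct-6-enoate | CC(C)=CCC[C@@H](C)CC(=O)OC(C)(C)C | intermediate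
3 | tert-butyl (3R,6E)-3,7-dimethyl-8-oxooct-6-enoate | O=C/C(C)=C/CC[C@@H](C)CC(=O)OC(C)(C)C | intermediate
4 | tert-butyl (3R,6E)-3,7-dimethylnon-6-en-8-ynoate | C#C/C(C)=C/CC[C@@H](C)CC(=O)OC(C)(C)C | intermediate
5 | (2,2,5-trimethyl-1,3-dioxan-5-yl)methanol | CC1(C)OCC(C)(CO)CO1 | starting material
6 | 2,2,5-trimethyl-1,3-dioxane-5-carbaldehyde | CC1(C)OCC(C)(C=O)CO1 | intermediate
7 | 2-(dimethoxymethyl)-2-methylpropane-1,3-diol | OCC(C)(CO)C(OC)OC | intermediate
8 | (2R)-2-(dimethoxymethyl)-3-hydroxy-2-methylpropyl benzoate | O=C(c1ccccc1)OC[C@@](C(OC)OC)(C)CO | intermediate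
9 | (2S)-2-(dimethoxymethyl)-2-methyl-3-oxopropyl benzoate | O=C(c1ccccc1)OC[C@@](C(OC)OC)(C)C=O | intermediate
10 | (2R,3E)-2-(dimethoxymethyl)-2,4-dimethyl-5-oxopent-3-en-1-yl benzoate | O=C(c1ccccc1)OC[C@@](C(OC)OC)(C)/C=C(\C)C=O | intermediate
11 | (2E,4R)-4-(dimethoxymethyl)-5-hydroxy-2,4-dimethylpent-2-enal | OC[C@@](C(OC)OC)(C)/C=C(\C)C=O | intermediate
12 | (2E,4R)-4-(dimethoxymethyl)-5-(dimethylsilyloxy)-2,4-dimethylpent-2-enal | C[SiH](C)OC[C@@](C(OC)OC)(C)/C=C(\C)C=O | intermediate
13 | tert-butyl (3R,6E)-8-({[(2R,3E)-2-(dimethoxymethyl)-2,4-dimethyl-5-oxopent-3-en-1-yl]oxy}dimethylsilyl)-3,7-dimethylnona-6,8-dienoate | C=C([Si](C)(C)OC[C@@](C(OC)OC)(C)/C=C(\C)C=O)/C(C)=C/CC[C@@H](C)CC(=O)OC(C)(C)C | intermediate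
14 | bridged cycloadduct: cyclohexene ring B (C5–C10) bridged from C7 to C5 by SiMe2–O–C19H2–C4; C4 carries CH3 and CH(OMe)2; C10 carries CH3 and CHO; H5 anti to C20; C9 side chain cis to C20 and C4; descriptors 4R,5S,9S,10R,13R (C9 and C10 change by Si priority only; same spatial arrangement as in 20) | C[Si]1(C)OC[C@@](C(OC)OC)(C)[C@H]2CC1=C(C)[C@@H](CC[C@@H](C)CC(=O)OC(C)(C)C)[C@]2(C)C=O | intermediate
15 | bridged methyl enol ether: 14 with the C10 formyl group replaced by CH=CH–OMe (E/Z mixture) | C[Si]1(C)OC[C@@](C(OC)OC)(C)[C@H]2CC1=C(C)[C@@H](CC[C@@H](C)CC(=O)OC(C)(C)C)[C@]2(C)C=COC | intermediate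
16 | tert-butyl (4R,5S,9R,10S,13R)-19-hydroxy-2,3,3-trimethoxy-2,3-secolabda-1,7-dien-15-oate | OC[C@@](C(OC)OC)(C)[C@H]1CC=C(C)[C@@H](CC[C@@H](C)CC(=O)OC(C)(C)C)[C@]1(C)C=COC | intermediate
17 | tert-butyl (4R,5S,9R,10S,13R)-19-acetoxy-2,3,3-trimethoxy-2,3-secolabda-1,7-dien-15-oate | CC(=O)OC[C@@](C(OC)OC)(C)[C@H]1CC=C(C)[C@@H](CC[C@@H](C)CC(=O)OC(C)(C)C)[C@]1(C)C=COC | intermediate
18 | tert-butyl (4R,5S,9R,10S,13R)-19-acetoxy-2,3-dioxo-2,3-secolabd-7-en-15-oate | CC(=O)OC[C@@](C=O)(C)[C@H]1CC=C(C)[C@@H](CC[C@@H](C)CC(=O)OC(C)(C)C)[C@]1(C)CC=O | intermediate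
19 | tert-butyl (2S,3R,4R,5S,9R,10S,13R)-19-acetoxy-2,3-dihydroxylabd-7-en-15-oate | CC(=O)OC[C@@]1(C)[C@H]2CC=C(C)[C@@H](CC[C@@H](C)CC(=O)OC(C)(C)C)[C@]2(C)C[C@H](O)[C@@H]1O | intermediate
20 | (3R)-5-[(1R,4aS,5R,6R,7S,8aS)-5-(acetoxymethyl)-6,7-dihydroxy-2,5,8a-trimethyl-1,4,4a,5,6,7,8,8a-octahydronaphthalen-1-yl]-3-methylpentanoic acid | CC(=O)OC[C@@]1(C)[C@H]2CC=C(C)[C@@H](CC[C@@H](C)CC(=O)O)[C@]2(C)C[C@H](O)[C@@H]1O | target

Total step count: 17. Longest linear sequence: 14 (steps 4–17, from 5).

**Steps most likely to fail**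

**1. Step 11.** Both new bonds form next to quaternary carbons, so the cycloaddition may be too slow and thermal loss of the silyl ether may outrun it. The facial bias exerted by C4 may also be weak.

The fallback uses a more electron-rich diene on a longer, less strained tether. It sets out from 2 and 11 and returns at 16.
- Ozonolysis of 2 (O3, then Me2S) should give tert-butyl (3R)-3-methyl-6-oxohexanoate F1.
- A Wittig reaction with 3-(triphenylphosphoranylidene)butan-2-one should give tert-butyl (3R,6E)-3,7-dimethyl-8-oxonon-6-enoate F2.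
- Kinetic enolisation at the methyl ketone (LDA, −78 °C), capture with iPr2SiCl2 and then with 11 (imidazole) would give the silaketal-tethered 2-silyloxy triene F3.
- Its type 2 cycloaddition (five-atom tether) should run at lower temperature to the bridged silyl enol ether aldehyde F4.
- Wittig methoxymethylenation gives the bridged bis(enol ether) F5.
- CsF/PhNTf2 cleaves only the enol O–Si bond and traps the regiodefined C7 enolate as the C7 enol triflate F6, in which O19 stays masked as the fluorodiisopropylsilyl ether.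
- Pd(OAc)2/PPh3/HCO2H/Bu3N reduces the triflate to the C7=C8 alkene fluorosilyl ether F7, and TBAF frees O19 to give 16.

**2. Step 10.** The Si–H bond may add to the enal carbonyl or add to the alkyne in the linear sense, and the labile Si–O bond may be lost on handling.

The fallback forms the C7–Si bond before the enal is present. It sets out from 4 and returns at 13.
- 4 alone is hydrosilylated with ethoxydimethylsilane under the same ruthenium catalysis to tert-butyl (3R,6E)-8-[ethoxy(dimethyl)silyl]-3,7-dimethylnona-6,8-dienoate F8, which can be purified from any regioisomer.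
- F8 is then heated with 11 and catalytic PPTS in toluene with removal of ethanol (alkoxysilane exchange) to give 13.

**3. Step 16.** Chelate control may be lost, giving closure to the diequatorial trans-diol, and simple reduction of the aldehydes may compete.

The fallback sets C3 afterwards by hydride delivery instead of in the C–C bond formation. It sets out from 18 and returns at 19.
- The 3-epimeric diol F9 obtained from 18 is silylated at the less hindered equatorial 2-OH (TBSCl, imidazole) to the 2-O-TBS ether F10.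
- F10 is oxidised (Dess–Martin periodinane) to the 3-ketone F11.
- F11 is reduced with L-Selectride, which attacks 4,4-disubstituted 3-ketones along the equatorial trajectory, to the axial 3-alcohol F12.
- F12 is desilylated (HF·pyridine) to 19.

**Further compounds**

F1 | step 11 | tert-butyl (3R)-3-methyl-6-oxohexanoate | O=CCC[C@@H](C)CC(=O)OC(C)(C)C
F2 | step 11 | tert-butyl (3R,6E)-3,7-dimethyl-8-oxonon-6-enoate | CC(=O)/C(C)=C/CC[C@@H](C)CC(=O)OC(C)(C)C
F3 | step 11 | silaketal-tethered 2-silyloxy triene (C7–O–Si(iPr)2–O–C19) | C=C(O[Si](C(C)C)(C(C)C)OC[C@@](C(OC)OC)(C)/C=C(\C)C=O)/C(C)=C/CC[C@@H](C)CC(=O)OC(C)(C)C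
F4 | step 11 | bridged silyl enol ether aldehyde | CC(C)[Si]1(C(C)C)OC[C@@](C(OC)OC)(C)[C@H]2CC(O1)=C(C)[C@@H](CC[C@@H](C)CC(=O)OC(C)(C)C)[C@]2(C)C=O
F5 | step 11 | bridged bis(enol ether) | CC(C)[Si]1(C(C)C)OC[C@@](C(OC)OC)(C)[C@H]2CC(O1)=C(C)[C@@H](CC[C@@H](C)CC(=O)OC(C)(C)C)[C@]2(C)C=COC
F6 | step 11 | C7 enol triflate, O19 fluorodiisopropylsilyl ether | CC(C)[Si](F)(C(C)C)OC[C@@](C(OC)OC)(C)[C@H]1CC(OS(=O)(=O)C(F)(F)F)=C(C)[C@@H](CC[C@@H](C)CC(=O)OC(C)(C)C)[C@]1(C)C=COC
F7 | step 11 | C7=C8 alkene, O19 fluorodiisopropylsilyl ether | CC(C)[Si](F)(C(C)C)OC[C@@](C(OC)OC)(C)[C@H]1CC=C(C)[C@@H](CC[C@@H](C)CC(=O)OC(C)(C)C)[C@]1(C)C=COC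
F8 | step 10 | tert-butyl (3R,6E)-8-[ethoxy(dimethyl)silyl]-3,7-dimethylnona-6,8-dienoate | C=C([Si](C)(C)OCC)/C(C)=C/CC[C@@H](C)CC(=O)OC(C)(C)C
F9 | step 16 | 3-epimeric (diequatorial) diol of 19 | CC(=O)OC[C@@]1(C)[C@H]2CC=C(C)[C@@H](CC[C@@H](C)CC(=O)OC(C)(C)C)[C@]2(C)C[C@H](O)[C@H]1O
F10 | step 16 | 2-O-TBS ether of F9 | CC(=O)OC[C@@]1(C)[C@H]2CC=C(C)[C@@H](CC[C@@H](C)CC(=O)OC(C)(C)C)[C@]2(C)C[C@H](O[Si](C)(C)C(C)(C)C)[C@H]1O
F11 | step 16 | 2-O-TBS 3-ketone | CC(=O)OC[C@@]1(C)[C@H]2CC=C(C)[C@@H](CC[C@@H](C)CC(=O)OC(C)(C)C)[C@]2(C)C[C@H](O[Si](C)(C)C(C)(C)C)C1=O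
F12 | step 16 | 2-O-TBS ether of 19 (axial 3-OH) | CC(=O)OC[C@@]1(C)[C@H]2CC=C(C)[C@@H](CC[C@@H](C)CC(=O)OC(C)(C)C)[C@]2(C)C[C@H](O[Si](C)(C)C(C)(C)C)[C@@H]1O
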